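**Retrosynthetic overview**
1. Last step: axial hydride reduction of the ring A α-hydroxy ketone 16 gives the trans-diol of the target 17.
2. Key C–C disconnection: the ring A C3–CH2 bond, made by trans-selective alkylation of the dianion of hydroxy ketone 13 with the ring B allylic iodide 8.
3. Ring A piece 13 comes from (S)-carvone: epoxidation trans to isopropenyl, LiAlH4, oxidation.
4. Ring B piece 8 comes from (1S,2S,4R)-limonene-1,2-diol: cyclic sulfate, bromide inversion to the syn-bromohydrin, ene chlorination, silylation, Finkelstein exchange.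
5. No ring is formed: both cyclohexanes are taken intact from the chiral pool (ring B series first, ring A series second, then union).

Assumption: diol 12 is written as its expected major epimer at the secondary carbinol; the other epimer gives the same ketone 13 in step 9.

**Step 1**
Reactants: 1 (1S,2S,4R)-1-methyl-4-(prop-1-en-2-yl)cyclohexane-1,2-diol [(+)-limonene-1,2-diol]
Product: 2 cyclic sulfite of 1 [(3aS,6R,7aS)-3a-methyl-6-(prop-1-en-2-yl)hexahydro-1,3,2-benzodioxathiole 2-oxide; both sulfur epimers]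
Conditions: SOCl2 (1.2 equiv), Et3N (2.5 equiv), CH2Cl2, 0 °C
Reagents that add atoms: thionyl chloride, O=S(Cl)Cl
Why: Cyclic sulfite formation; the secondary hydroxyl is sulfinylated first and the tertiary hydroxyl closes the five-membered ring after the ring flips to the diequatorial-diol conformer, with no carbon stereocentre touched.

**Step 2**
Reactants: 2 cyclic sulfite
Product: 3 cyclic sulfate of 1 [(3aS,6R,7aS)-3a-methyl-6-(prop-1-en-2-yl)hexahydro-1,3,2-benzodioxathiole 2,2-dioxide]
Conditions: RuCl3·3H2O (0.5 mol %), NaIO4 (1.1 equiv), MeCN/CCl4/H2O, 0 °C, 10 min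
Reagents that add atoms: sodium metaperiodate NaIO4, [Na+].[O-]I(=O)(=O)=O
Why: Sharpless cyclic sulfate protocol (catalytic ruthenium tetroxide oxidation at sulfur), which is complete within minutes at 0 °C and, with periodate limiting, is expected to outrun attack on the 1,1-disubstituted alkene.

**Step 3**
Reactants: 3 cyclic sulfate
Product: 5 (1S,2R,4R)-2-bromo-1-methyl-4-(prop-1-en-2-yl)cyclohexan-1-ol, via lithium bromo sulfate 4 (not isolated)
Conditions: LiBr (1.2 equiv), THF, rt → 50 °C; then H2SO4 (cat.), H2O (2 equiv), THF, rt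
Reagents that add atoms: lithium bromide LiBr, [Li+].[Br-]
Why: SN2 opening of the cyclic sulfate by bromide at the secondary carbon with inversion (the tied-up tertiary oxygen cannot form an epoxide), then S–O hydrolysis of the tertiary sulfate with retention, which places bromine cis to the tertiary hydroxyl (syn-bromohydrin).

**Step 4**
Reactants: 5 syn-bromohydrin
Product: 6 (1S,2R,4R)-2-bromo-4-(3-chloroprop-1-en-2-yl)-1-methylcyclohexan-1-ol
Conditions: Ca(OCl)2 (0.6 equiv), CO2 (dry ice), CH2Cl2/H2O, 0 °C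
Reagents that add atoms: calcium hypochlorite Ca(OCl)2, [Ca+2].[O-]Cl.[O-]Cl
Why: Ene-type allylic chlorination by hypochlorous acid; electrophilic chlorine adds to the terminal alkene carbon and a methyl proton is lost, giving the 2-substituted allyl chloride without touching the stereocentres.

**Step 5**
Reactants: 6 allylic chloride
Product: 7 {[(1S,2R,4R)-2-bromo-4-(3-chloroprop-1-en-2-yl)-1-methylcyclohexyl]oxy}trimethylsilane
Conditions: TMSOTf (1.3 equiv), 2,6-lutidine (2 equiv), CH2Cl2, −78 → 0 °C
Reagents that add atoms: trimethylsilyl trifluoromethanesulfonate, C[Si](C)(C)OS(=O)(=O)C(F)(F)F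
Why: O-silylation of the tertiary alcohol so that it cannot quench the enolate in step 10.

**Step 6**
Reactants: 7 silyl ether allylic chloride
Product: 8 {[(1S,2R,4R)-2-bromo-4-(3-iodoprop-1-en-2-yl)-1-methylcyclohexyl]oxy}trimethylsilane
Conditions: NaI (3 equiv), acetone, rt, dark
Reagents that add atoms: sodium iodide NaI, [Na+].[I-]
Why: Finkelstein exchange (SN2) at the primary allylic carbon; the hindered secondary ring bromide does not react.

**Step 7**
Reactants: 9 (S)-(+)-carvone [(5S)-2-methyl-5-(prop-1-en-2-yl)cyclohex-2-en-1-one]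
Product: 10 (1S,4S,6S)-1-methyl-4-(prop-1-en-2-yl)-7-oxabicyclo[4.1.0]heptan-2-one
Conditions: 30% H2O2, NaOH (aq., 0.3 equiv), MeOH, −10 → 0 °C
Reagents that add atoms: hydrogen peroxide, OO
Why: Weitz–Scheffer nucleophilic epoxidation; hydroperoxide adds axially to the enone anti to the isopropenyl group, so the epoxide, and with it the tertiary C–O stereocentre of ring A, forms trans to isopropenyl.

**Step 8**
Reactants: 10 epoxy ketone
Product: 12 (1S,2R,4S)-1-methyl-4-(prop-1-en-2-yl)cyclohexane-1,2-diol, via epoxy alcohol aluminate 11 (not isolated)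
Conditions: LiAlH4 (2 equiv), THF, 0 °C → reflux; H2O/NaOH work-up
Reagents that add atoms: none
Why: Hydride reduction; LiAlH4 reduces the ketone and then opens the trisubstituted epoxide by SN2 attack at the secondary carbon, so the tertiary C–O bond from step 7 is kept (the new secondary carbinol is oxidised in step 9, so its configuration does not matter).

**Step 9**
Reactants: 12 diol
Product: 13 (2S,5S)-2-hydroxy-2-methyl-5-(prop-1-en-2-yl)cyclohexan-1-one
Conditions: 2-iodoxybenzoic acid (IBX, 1.5 equiv), DMSO, rt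
Reagents that add atoms: none
Why: Hypervalent iodine oxidation of the secondary alcohol to the α-hydroxy ketone without C–C cleavage; the tertiary alcohol and the alkene are inert and no stereocentre is touched.

**Step 10**
Reactants: 13 (2S,5S)-2-hydroxy-2-methyl-5-(prop-1-en-2-yl)cyclohexan-1-one; 8 ring B allylic iodide
Product: 16 (2S,5S,6R)-6-{2-[(1R,3R,4S)-3-bromo-4-hydroxy-4-methylcyclohexyl]prop-2-en-1-yl}-2-hydroxy-2-methyl-5-(prop-1-en-2-yl)cyclohexan-1-one, via dilithium alkoxide enolate 14 (not isolated), via ring B silyl ether 15 (not isolated)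
Conditions: LiN(iPr)2 (2.2 equiv), THF, −78 → −40 °C; 8, DMPU, −78 → −20 °C; then 1 M HCl, THF, 0 °C → rt
Reagents that add atoms: none
Why: Enolate alkylation (SN2 at the allylic iodide); two equivalents of base give the alkoxide enolate at the only enolisable carbon and the electrophile adds anti to the neighbouring isopropenyl group, setting the new stereocentre trans (diequatorial, also the thermodynamic epimer), after which dilute acid removes the silyl group.

**Step 11**
Reactants: 16 α-hydroxy ketone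
Product: 17 (1S,2S,3R,4S)-3-{2-[(1R,3R,4S)-3-bromo-4-hydroxy-4-methylcyclohexyl]prop-2-en-1-yl}-1-methyl-4-(prop-1-en-2-yl)cyclohexane-1,2-diol (target)
Conditions: NaBH4 (1.5 equiv), MeOH, −20 → 0 °C
Reagents that add atoms: none
Why: Borohydride reduction of a cyclohexanone; the axial methyl group next to the carbonyl blocks equatorial approach, so hydride adds axially and gives the equatorial alcohol, trans to both the tertiary hydroxyl and the allylic side chain.

**Compound list**
1 | (1S,2S,4R)-1-methyl-4-(prop-1-en-2-yl)cyclohexane-1,2-diol [(+)-limonene-1,2-diol] | CC(=C)[C@@H]1CC[C@](C)(O)[C@@H](O)C1 | starting material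
2 | cyclic sulfite of 1, (3aS,6R,7aS)-3a-methyl-6-(prop-1-en-2-yl)hexahydro-1,3,2-benzodioxathiole 2-oxide (both sulfur epimers) | CC(=C)[C@@H]1CC[C@]2(C)OS(=O)O[C@H]2C1 | intermediate
3 | cyclic sulfate of 1, (3aS,6R,7aS)-3a-methyl-6-(prop-1-en-2-yl)hexahydro-1,3,2-benzodioxathiole 2,2-dioxide | CC(=C)[C@@H]1CC[C@]2(C)OS(=O)(=O)O[C@H]2C1 | intermediate
4 | lithium (1S,2R,4R)-2-bromo-1-methyl-4-(prop-1-en-2-yl)cyclohexyl sulfate | CC(=C)[C@@H]1CC[C@](C)(OS(=O)(=O)[O-])[C@H](Br)C1.[Li+] | intermediate
5 | (1S,2R,4R)-2-bromo-1-methyl-4-(prop-1-en-2-yl)cyclohexan-1-ol (syn-bromohydrin) | CC(=C)[C@@H]1CC[C@](C)(O)[C@H](Br)C1 | intermediate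
6 | (1S,2R,4R)-2-bromo-4-(3-chloroprop-1-en-2-yl)-1-methylcyclohexan-1-ol | C=C(CCl)[C@@H]1CC[C@](C)(O)[C@H](Br)C1 | intermediate
7 | {[(1S,2R,4R)-2-bromo-4-(3-chloroprop-1-en-2-yl)-1-methylcyclohexyl]oxy}trimethylsilane | C=C(CCl)[C@@H]1CC[C@](C)(O[Si](C)(C)C)[C@H](Br)C1 | intermediate
8 | {[(1S,2R,4R)-2-bromo-4-(3-iodoprop-1-en-2-yl)-1-methylcyclohexyl]oxy}trimethylsilane | C=C(CI)[C@@H]1CC[C@](C)(O[Si](C)(C)C)[C@H](Br)C1 | intermediate
9 | (S)-(+)-carvone, (5S)-2-methyl-5-(prop-1-en-2-yl)cyclohex-2-en-1-one | CC1=CC[C@@H](CC1=O)C(C)=C | starting material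
10 | (1S,4S,6S)-1-methyl-4-(prop-1-en-2-yl)-7-oxabicyclo[4.1.0]heptan-2-one (epoxide trans to isopropenyl) | CC(=C)[C@H]1C[C@@H]2O[C@]2(C)C(=O)C1 | intermediate
11 | epoxy alcohol from 10, hydroxyl on the face of the epoxide oxygen, present as its alkoxyaluminate | CC(=C)[C@H]1C[C@@H]2O[C@]2(C)[C@H](O)C1 | intermediate
12 | (1S,2R,4S)-1-methyl-4-(prop-1-en-2-yl)cyclohexane-1,2-diol | CC(=C)[C@H]1CC[C@](C)(O)[C@H](O)C1 | intermediate
13 | (2S,5S)-2-hydroxy-2-methyl-5-(prop-1-en-2-yl)cyclohexan-1-one | CC(=C)[C@H]1CC[C@](C)(O)C(=O)C1 | intermediate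
14 | dilithium alkoxide enolate of 13 | [Li+].[Li+].CC(=C)[C@H]1CC[C@](C)([O-])C([O-])=C1 | intermediate
15 | (2S,5S,6R)-6-{2-[(1R,3R,4S)-3-bromo-4-methyl-4-(trimethylsilyloxy)cyclohexyl]prop-2-en-1-yl}-2-hydroxy-2-methyl-5-(prop-1-en-2-yl)cyclohexan-1-one | C=C(C[C@@H]1[C@@H](C(=C)C)CC[C@](C)(O)C1=O)[C@@H]1CC[C@](C)(O[Si](C)(C)C)[C@H](Br)C1 | intermediate
16 | (2S,5S,6R)-6-{2-[(1R,3R,4S)-3-bromo-4-hydroxy-4-methylcyclohexyl]prop-2-en-1-yl}-2-hydroxy-2-methyl-5-(prop-1-en-2-yl)cyclohexan-1-one | C=C(C[C@@H]1[C@@H](C(=C)C)CC[C@](C)(O)C1=O)[C@@H]1CC[C@](C)(O)[C@H](Br)C1 | intermediate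
17 | (1S,2S,3R,4S)-3-{2-[(1R,3R,4S)-3-bromo-4-hydroxy-4-methylcyclohexyl]prop-2-en-1-yl}-1-methyl-4-(prop-1-en-2-yl)cyclohexane-1,2-diol | C=C(C[C@@H]1[C@@H](C(=C)C)CC[C@](C)(O)[C@H]1O)[C@@H]1CC[C@](C)(O)[C@H](Br)C1 | target

**Totals**
Total step count: 11 (steps 1–6 ring B series, steps 7–9 ring A series, steps 10–11 union and finish).
Longest linear sequence: 8 steps (1 → 8 by steps 1–6, then steps 10 and 11).

**Steps most likely to fail**

Step 2 (oxidation of sulfite 2 beside the isopropenyl group). Ruthenium tetroxide can cleave the electron-rich alkene if the sulfur oxidation is not fast enough. The fallback sets out from 1 and comes back at 5, masking the alkene as a ketone and rebuilding it afterwards. Ozonolysis of 1 (O3, CH2Cl2/MeOH, −78 °C; then Me2S) gives the methyl ketone diol F1. SOCl2/Et3N gives the keto cyclic sulfite F2, and RuCl3·3H2O/NaIO4, now with no alkene present, gives the keto cyclic sulfate F3. LiBr opens it to the lithium keto bromo sulfate F4, which is hydrolysed (cat. H2SO4, H2O, THF) to the bromohydrin methyl ketone F5. Non-basic Takai–Lombardo methylenation (Zn, CH2Br2, TiCl4, THF/CH2Cl2) restores the isopropenyl group and gives 5.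

Step 3 (bromide opening of cyclic sulfate 3). In the trans-fused chair of 3 the isopropenyl group is axial on the face from which bromide must enter, so the SN2 step has to pass through a twist-boat and may lose out to ionisation at the tertiary C–O bond. The fallback sets out from 1 and comes back at 5, and it removes the axial group during the displacement. Compound 1 is taken to the methyl ketone diol F1 and the keto cyclic sulfite F2 as above. The ring carbon bearing the acetyl group is now enolisable, and catalytic TsOH (CH2Cl2) equilibrates it to the 4-epi keto cyclic sulfite F6, in which acetyl is equatorial on the trans-fused chair. RuCl3·3H2O/NaIO4 gives the 4-epi keto cyclic sulfate F7, and bromide then enters axially past hydrogen atoms only, giving the lithium 4-epi bromo sulfate F8. Hydrolysis gives the 4-epi bromohydrin ketone F9, and a second TsOH equilibration returns the acetyl carbon to the all-equatorial bromohydrin methyl ketone F5. Methylenation as above gives 5.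

Step 10 (alkylation of the unprotected hydroxy ketone as its dianion). Aggregation of the alkoxide enolate, proton transfer or O-alkylation could lower the yield and the trans selectivity. The fallback sets out from 13 (with chloride 7 as partner) and comes back at 16, replacing the SN2 alkylation by a palladium-catalysed allylation. Compound 13 is silylated (TMSCl, imidazole, DMF) to the α-silyloxy ketone F10. LiN(SiMe3)2 (THF, −78 °C) gives its lithium enolate F11. This is allylated with allylic chloride 7 under Pd(PPh3)4 catalysis (zerovalent palladium, Tsuji–Trost reaction through the symmetrical 2-substituted π-allyl complex) to give the bis(trimethylsilyl) ether F12. 1 M HCl in THF cleaves both silyl groups and gives 16.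

**Further compounds**
F1 | step 2 | 1-[(1R,3S,4S)-3,4-dihydroxy-4-methylcyclohexyl]ethan-1-one (methyl ketone diol) | CC(=O)[C@@H]1CC[C@](C)(O)[C@@H](O)C1
F2 | step 2 | keto cyclic sulfite, cyclic sulfite of F1 (both sulfur epimers) | CC(=O)[C@@H]1CC[C@]2(C)OS(=O)O[C@H]2C1
F3 | step 2 | keto cyclic sulfate, cyclic sulfate of F1 | CC(=O)[C@@H]1CC[C@]2(C)OS(=O)(=O)O[C@H]2C1
F4 | step 2 | lithium (1S,2R,4R)-4-acetyl-2-bromo-1-methylcyclohexyl sulfate | CC(=O)[C@@H]1CC[C@](C)(OS(=O)(=O)[O-])[C@H](Br)C1.[Li+]
F5 | step 2 | 1-[(1R,3R,4S)-3-bromo-4-hydroxy-4-methylcyclohexyl]ethan-1-one (bromohydrin methyl ketone) | CC(=O)[C@@H]1CC[C@](C)(O)[C@H](Br)C1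
F6 | step 3 | 4-epi keto cyclic sulfite (acetyl-bearing carbon inverted; both sulfur epimers) | CC(=O)[C@H]1CC[C@]2(C)OS(=O)O[C@H]2C1
F7 | step 3 | 4-epi keto cyclic sulfate | CC(=O)[C@H]1CC[C@]2(C)OS(=O)(=O)O[C@H]2C1
F8 | step 3 | lithium (1S,2R,4S)-4-acetyl-2-bromo-1-methylcyclohexyl sulfate | CC(=O)[C@H]1CC[C@](C)(OS(=O)(=O)[O-])[C@H](Br)C1.[Li+]
F9 | step 3 | 1-[(1S,3R,4S)-3-bromo-4-hydroxy-4-methylcyclohexyl]ethan-1-one (4-epi bromohydrin ketone) | CC(=O)[C@H]1CC[C@](C)(O)[C@H](Br)C1
F10 | step 10 | (2S,5S)-2-methyl-5-(prop-1-en-2-yl)-2-(trimethylsilyloxy)cyclohexan-1-one | CC(=C)[C@H]1CC[C@](C)(O[Si](C)(C)C)C(=O)C1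
F11 | step 10 | lithium enolate of F10 | [Li+].CC(=C)[C@H]1CC[C@](C)(O[Si](C)(C)C)C([O-])=C1
F12 | step 10 | bis(trimethylsilyl) ether of 16 | C=C(C[C@@H]1[C@@H](C(=C)C)CC[C@](C)(O[Si](C)(C)C)C1=O)[C@@H]1CC[C@](C)(O[Si](C)(C)C)[C@H](Br)C1
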